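The south run held 1.36 reagent per substrate and had made 82.2% product after 4.00 d. The north flask held less reagent per substrate, so, taking one reagent per product, I set its ceiling at 70.0% of the charge: reagent was the limiting reagent.

the same everywhere: reagent 0.273 M; capture agent 0.0195 M; free catalyst 7.8 mM
- north: substrate 0.39 M (in portions, 3); the very flask that is asked about, followed so far; portions every 4.0 h
- south: substrate 0.20 M (in portions, 3); run made earlier; portions every 4.0 h
- flask: substrate 0.39 M (in portions, 3); the portions of substrate follow each other after 4.0 h, the first at the start; time 4.0 d

north run (percent of the substrate charged)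

| time / h | catalyst intermediate C / % | catalyst intermediate E / % | substrate / % | product / % | catalyst intermediate D / % | trapped intermediate / % |
|---|---|---|---|---|---|---|
| 4.00 | 0 | 0 | 31.2 | 1.9 | 0 | 0 |
| 8.00 | 0.4 | 0.4 | 61.2 | 5.1 | 0 | 0.2 |
| 15.0 | 0 | 0 | 86.9 | 12.5 | 0.1 | 0.2 |
| 25.0 | 0 | 0.4 | 78.2 | 21.5 | 0 | 0 |
| 50.0 | 0 | 0.1 | 57.8 | 41.7 | 0 | 0 |

south run (percent of the substrate charged)

| time / d | catalyst intermediate C / % | catalyst intermediate E / % | substrate / % | product / % | catalyst intermediate D / % | trapped intermediate / % |
|---|---|---|---|---|---|---|
| 0.333 | 0 | 0.4 | 59.3 | 6.8 | 0 | 0 |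
| 1.04 | 0.1 | 0.5 | 70.6 | 29.1 | 0 | 0.2 |
| 1.67 | 0 | 0 | 54.1 | 45.7 | 0 | 0 |
| 3.00 | 0 | 0.1 | 29.0 | 70.4 | 0 | 0.8 |
| 4.00 | 0 | 0.7 | 17.3 | 82.2 | 0.2 | 0 |

(standard deviation of a reading: 0.3 percentage points)

- a reading at the moment of an addition is taken just before it
- percentages count the whole charge, also what has not yet gone in

- the species that holds most of what was charged as substrate, at 4.0 d (substrate / catalyst intermediate C / trapped intermediate / catalyst intermediate D / catalyst intermediate E / product)
- the largest share itself, whichever of these holds it, in percent of the substrate charged

I ran the north flask slowly in my head. At first substrate was still going in, and after 4.00 h free substrate stood at 31.2% against 1.9% product. No north reading of catalyst intermediates C, D, E or trapped intermediate rose above 0.4%, with a scatter of 0.3 percentage points, so I let substrate and product carry the balance.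

In the middle, free substrate lost a third of itself between 15.0 h and 50.0 h. Yet the pace of product went from 0.00900 /h of the charge to 0.00808 /h.

The end was what mattered. I defined the reach time as the moment when the last pace, drawn straight on from the last reading, meets the ceiling: 85.0 h. That came before 96 h, so I committed to product, just under 70.0%.

The forecast said product at 60%, expecting rates to decline “over the next 46 h as reagent runs low”.

The flask gave product at 68.1%, with substrate at 31.7% and 0.834% of the reagent left at 4.00 d.

    reagent + free catalyst → catalyst intermediate A (k = 140 /M/h)
    catalyst intermediate A ⇌ catalyst intermediate B (K = 0.660, k = 1.00 /h)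
    substrate + catalyst intermediate B ⇌ catalyst intermediate C (K = 0.890 /M, k = 11.0 /M/h)
    catalyst intermediate C ⇌ released group + catalyst intermediate D (K = 0.260 M, k = 86.0 /h)
    catalyst intermediate D → catalyst intermediate E (k = 44.0 /h)
    catalyst intermediate E → free catalyst + product (k = 4.30 /h)
    catalyst intermediate C + capture agent → trapped intermediate (k = 2.00 /M/h)

That was 8.1 points above the forecast and 1.9 points below my ceiling. A neighbouring flask, changed in free catalyst and nothing else, had 0.0047 M of it, 0.603 of the recipe's amount. Counting time in proportion to catalyst stretched its reach time to 141 h, later than 96 h, so on this reckoning that flask stopped short of the ceiling. By the same count its end lay on the north line, drawn straight on, at 57.8 h, which reads 48.0%. That flask gave 47.8% product, with 30.1% of its reagent unused.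

The runs come from a simulation for an exercise, noise included.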